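## Structural features

The target is a cembrane-type diterpenoid: a 14-membered carbocycle (C1–C14) spanned by a seven-membered α-methylene lactone, O–C12–C13–C14–C1–C15–C16, with the exocyclic methylene C17 on C15 and the ester oxygen on the fully substituted C12. The carbocycle carries a Z-trisubstituted alkene (C7=C8, methyl on C8) and five stereocentres: C1 (S), the vicinal pair C3 (S, secondary alcohol)/C4 (R, tertiary methyl carbinol) and the vicinal pair C11 (R, secondary alcohol)/C12 (S, tertiary lactone carbinol). C1 stands alone, two carbons away from either pair, so it needs its own control element. The fragile groups are the α-methylene lactone (a Michael acceptor), the tertiary ester and tertiary alcohol (ionisation or elimination under strong acid), and the C3 hydroxyl, which sits δ to the lactone carbonyl C16 and could translactonise to a six-membered lactone once it is free. The real difficulty is twofold: acylating the hindered tertiary C12 oxygen inside a medium ring, and closing a 14-membered ring that contains a geometrically defined trisubstituted alkene. The key step exploits the fact that the C13–C14 bond of the lactone ring is an unfunctionalised CH2–CH2 link between the quaternary C12 and the stereogenic C1. That bond can be made as an alkene from two vinyl groups after the ester bond already exists, and then saturated.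

## Logic of the disconnections

36 from 35, and 35 from 31. The bonds cut are the three O–Si bonds and then the exocyclic C15=C17 bond. The Michael acceptor and the free C3 hydroxyl are the most fragile features and should appear last. The gain is that 31 is a saturated lactone that tolerates enolate and organometallic chemistry. The demand is that C15 be the only enolisable position and that the last deprotection be mild and non-basic.

31 from 29 (through 30). The bond cut is C8–C9, between an alkene carbon and a methylene. It is remote from every stereocentre, and its two ends (a vinyl iodide and a terminal alkene) stay inert until they are called on. The gain is that the macrocycle opens to a chain with the Z geometry of C7=C8 already fixed. The demand is high dilution, retention of alkene geometry, and a C13–C14 bond that is already saturated, since an allylic tertiary ester would ionise with palladium.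

29 from 28, 27, 26 and 25. The bond cut is C9=C10, followed by functional-group changes at C10 and C11. A third terminal alkene must not be present during the metathesis, so C10 is carried as the oxygenated carbon of a ketal. The gain is that 25 holds the C10/C11 diol as its only ketal while C3/C4 are silyl ethers, so unmasking C10 requires no choice between two ketals. The demand is that the ketal be hydrolysed without loss of the silyl ethers and that 28 not epimerise at C11.

25 from 24, and 24 from 23. The bond cut is C13–C14, taken back to C13=C14 and then to two vinyl groups. This is the only ring bond of the lactone that bears no functionality and no stereochemical information. The gain is that the seven-membered ring is closed at carbon, so no tertiary alcohol has to be lactonised. The demand is site selectivity among three alkenes and cyclisation in preference to oligomerisation.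

23 from 20 and 4. The bond cut is the ester bond C16–O. Made between two open-chain fragments, this hindered ester can be forced with an alkoxide and an acid chloride. The gain is two fragments of similar size, each with its stereocentres complete. The demand is an acid without an α-stereocentre (met: C15 is a methylene) and an alcohol whose neighbouring oxygens cannot migrate (met: the ketal).

4 from 3, 2 and 1. The bonds cut are C12–CH3 and then C12–C13. Both are carbonyl additions, and C11 comes from the chiral pool. The gain is that the fragment is three steps from 1. The demand is that the second addition be chelation-controlled and that the order (vinyl first, methyl second) be the one that gives (S)-C12.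

20 from 18 (through 19), and 18 from 16 and 17. The bond cut is C1–C15. An allylic alkylation makes the isolated stereocentre C1 and the C14 vinyl group in one step. The gain is a linear allylic carbonate and a commodity malonate. The demand is branched regioselectivity, catalyst control of the face, and a pure E carbonate.

16 from 15, 14 and 13; 13 from 12; 12 from 11. The bonds cut are the carbonate C–O, C1=C14 (cross-metathesis) and C2–C3 (allylation). The gain is an α-branched aldehyde with no α-hydrogen. The demand is reagent control at C3, because the neighbouring quaternary C4 (methyl versus chain) offers little bias.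

11 from 9 (through 10), 9 from 8, 8 from 6 (through 7), 6 from 5. The bonds cut are the original vinyl C=C (giving the C3 aldehyde), C7=C8 (iodo-olefination) and the original trisubstituted C=C. The gain is that 5 supplies C2–C8 with C4 in the correct configuration. The demand is that the two alkenes of 5 be cleaved one after the other, the electron-rich one first, and that the olefination give the Z-iodoalkene.

## Other disconnections considered

Alternative 1: The cut is the C4–C5 bond of the carbocycle, taken back to an alkyne. Forward, the seco diyne lactone A1, with both alkynes methyl-capped, would be closed by the molybdenum alkylidyne Mo(≡CC6H4OCH3)(OSi(C6H5)3)3 to the 14-membered cycloalkyne A2, with the two caps lost as a volatile alkyne. The C3 propargylic oxygen would then direct the conversion of C4≡C5 into the C4 methyl carbinol and the C5 methylene, for example by trans-hydrometallation, methyl coupling, hydroxyl-directed epoxidation and reductive opening.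
- In its favour: alkyne metathesis ignores alkenes, so the Z C7=C8 alkene cannot interfere, and the macrocyclisation has no alkene geometry to control.
- Against it here: C4, a quaternary stereocentre that the chosen route obtains from 5, would have to be created late, on the macrocycle, by several transformations whose facial selectivity depends on an unknown ring conformation. The skipped enyne in A1 and A2 (C4≡C5–C6–C7=C8) is prone to isomerisation. The hindered tertiary lactone still has to be made beforehand.
- Comparison: structurally this plan attacks the macrocycle and leaves the lactone problem open, whereas the chosen plan solves the lactone and leaves the macrocycle to a later coupling. Mechanistically both are metatheses driven by loss of a volatile by-product. For the 14-membered ring the alkyne version is at least the equal of the palladium coupling of step 22, and probably the more predictable. In step economy it is weaker, because the elaboration of C3–C5 replaces two stereocentres that the chosen route sets in two steps.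

Alternative 2: The cut removes C16 as carbon monoxide and breaks C15–C16 and C16–O together. Forward, the macrocyclic enol triflate A3 (triflate on C15, free C12 hydroxyl) would add oxidatively to zerovalent palladium from Pd(P(C6H5)3)4 and insert CO, and the tertiary hydroxyl would capture the acylpalladium. This gives the protected target A4, with the lactone ring and the exocyclic methylene made in one operation.
- In its favour: no separate enolate chemistry is needed for the methylene, the Michael acceptor appears only at the end, and an acylpalladium held next to the alcohol is a good way to acylate a hindered tertiary oxygen. On these three points the alternative equals or betters the chosen plan, which spends one step on the esterification and a multi-operation step on the methylenation.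
- Against it: A3 requires a methyl ketone on C1 to be converted regioselectively into the terminal enol triflate without epimerising C1, which is α to that ketone. Closing a seven-membered ring by carbonylative lactonisation is less favourable than the usual five- and six-membered cases, so reduction or intermolecular capture of the acylpalladium can compete. The 14-membered ring would have to be closed without the lactone in place.
- Comparison: the chosen plan sets C1 once, β to the carbonyl where it cannot epimerise, and forms the seven-membered ring by a reaction type with direct precedent for that ring size. The alternative is shorter at the end but carries more risk at C1 and in the ring-size dependence of the carbonylation.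

Alternative 3: The cut is the C8–C9 bond. Forward, the seco lactone A5, carrying the C11 vinyl group and the Z-iodoalkene, would be hydroborated at C9=C10 with 9-borabicyclo[3.3.1]nonane and coupled with Pd(dppf)Cl2 and Cs2CO3 to the bicyclic lactone A6.
- In its favour: the Z geometry of C7=C8 is set in an open chain and carried through with retention, the new bond is remote from all stereocentres, and both coupling handles are inert during the build-up.
- Against it: a B-alkyl coupling at high dilution must compete with protodeboronation and β-hydride elimination, and the disconnection does not say how the tertiary lactone in A5 arises.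
- Comparison: this is a partner and not a rival. The chosen route uses the same closure as step 22 (29 to 31), so on the macrocycle the two plans are equal, and in step count they are the same. They differ in which event is treated as strategic: taking the metathesis as key step answers the question alternative 3 leaves open, whereas alternative 3 alone would fall back on lactonising a tertiary alcohol.

Key step: step 16

Remark 1: atoms are numbered as in the cembrane skeleton: ring carbons C1–C14, lactone carbons C15 (α) and C16 (carbonyl), exocyclic methylene C17.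
Remark 2 (assumption): in step 13 the (Sa,S,S) phosphoramidite is taken to steer the malonate to the allyl face that gives (R)-18, the sense usual for alkyl-substituted allyl carbonates; the mirror-image ligand would be used if the sense were the reverse.
Remark 3: the configurations of 23 and 24 were checked centre by centre (C1, C3, C4, C11, C12) against 36 and correspond. The C3/C4 diol is carried as silyl ethers rather than as a second ketal, so that C10 can be unmasked after ring closure without discriminating between two ketals.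

## Route

Step 1
Reactants: 1 (R)-glyceraldehyde acetonide [(4R)-2,2-dimethyl-1,3-dioxolane-4-carbaldehyde]
Product: 2 1-[(4R)-2,2-dimethyl-1,3-dioxolan-4-yl]prop-2-en-1-ol (both carbinol epimers)
Conditions: CH2=CHMgBr, THF, −78 °C to 0 °C; aqueous work-up
Reagents that add atoms: vinylmagnesium bromide, C=C[Mg]Br
Why: Grignard 1,2-addition to the aldehyde forms the C12–C13 bond; the epimer mixture at the carbinol is of no consequence because this centre becomes a ketone in step 2, and C11 comes unchanged from the chiral pool.

Step 2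
Reactants: 2 1-[(4R)-2,2-dimethyl-1,3-dioxolan-4-yl]prop-2-en-1-ol
Product: 3 1-[(4R)-2,2-dimethyl-1,3-dioxolan-4-yl]prop-2-en-1-one
Conditions: Dess–Martin periodinane, CH2Cl2, 0 °C to rt; used crude
Reagents that add atoms: none
Why: Dess–Martin oxidation of the secondary allylic alcohol is fast and non-basic, which should spare the ketal and the α-alkoxy centre C11; the enone is a Michael acceptor and is taken on at once.

Step 3
Reactants: 3 1-[(4R)-2,2-dimethyl-1,3-dioxolan-4-yl]prop-2-en-1-one
Product: 4 (2S)-2-[(4R)-2,2-dimethyl-1,3-dioxolan-4-yl]but-3-en-2-ol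
Conditions: CH3MgBr, Et2O/CH2Cl2, −78 °C
Reagents that add atoms: methylmagnesium bromide, C[Mg]Br
Why: Chelation-controlled (Cram chelate) 1,2-addition: magnesium bridges the ketone oxygen and the ring oxygen on C11, and methyl should enter on the face of the chelate that carries the C11 hydrogen, away from C10, which gives (S)-C12; methyl Grignard reagents add 1,2 to enones when no copper is present.

Step 4
Reactants: 5 (R)-linalool [(3R)-3,7-dimethylocta-1,6-dien-3-ol]
Product: 6 (3R)-3,7-dimethyl-3-(triethylsilyloxy)octa-1,6-diene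
Conditions: Et3SiOTf, 2,6-lutidine, CH2Cl2, −78 °C to 0 °C
Reagents that add atoms: triethylsilyl trifluoromethanesulfonate, CC[Si](CC)(CC)OS(=O)(=O)C(F)(F)F
Why: Silyl triflate silylation of a tertiary alcohol; the carbinol carbon is the future C4 and already has the required configuration.

Step 5
Reactants: 6 (3R)-3,7-dimethyl-3-(triethylsilyloxy)octa-1,6-diene
Product: 8 (4R)-4-methyl-4-(triethylsilyloxy)hex-5-enal, via ozonide 7 (not isolated)
Conditions: O3 (1 equiv, Sudan Red 7B end point), CH2Cl2, −78 °C; then PPh3, −78 °C to rt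
Reagents that add atoms: ozone, [O-][O+]=O
Why: Ozonolysis to a dye end point is selective for the electron-rich trisubstituted alkene over the vinyl group, which is monosubstituted and flanked by the silyloxy-bearing quaternary carbon; reductive work-up gives the aldehyde that becomes C7.

Step 6
Reactants: 8 (4R)-4-methyl-4-(triethylsilyloxy)hex-5-enal
Product: 9 (3R,6Z)-7-iodo-3-methyl-3-(triethylsilyloxy)octa-1,6-diene
Conditions: [Ph3PCH2CH3]I, n-BuLi, THF, rt; I2, −78 °C; NaN(SiMe3)2, −20 °C; then 8, −78 °C
Reagents that add atoms: (1-iodoethylidene)triphenylphosphorane (made in the flask), CC(I)=P(c1ccccc1)(c1ccccc1)c1ccccc1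
Why: Stork–Zhao-type Wittig olefination with the α-iodo ylide; unstabilised α-halo ylides react under kinetic control to give the Z-iodoalkene (iodine cis to the chain), which fixes the future C7=C8 geometry.

Step 7
Reactants: 9 (3R,6Z)-7-iodo-3-methyl-3-(triethylsilyloxy)octa-1,6-diene
Product: 11 (2R,5Z)-6-iodo-2-methyl-2-(triethylsilyloxy)hept-5-enal, via diol 10 (not isolated)
Conditions: OsO4 (2 mol %), NaIO4, 2,6-lutidine, dioxane/H2O, rt
Reagents that add atoms: osmium tetroxide, O=[Os](=O)(=O)=O (oxygen donor; re-formed by sodium periodate, [Na+].[O-]I(=O)(=O)=O)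
Why: Lemieux–Johnson cleavage; osmylation should take the vinyl group and leave the iodoalkene, which is trisubstituted, shielded by iodine and electron-poor; the aldehyde (future C3) has no α-hydrogen and cannot epimerise.

Step 8
Reactants: 11 (2R,5Z)-6-iodo-2-methyl-2-(triethylsilyloxy)hept-5-enal
Product: 12 (4S,5R,8Z)-9-iodo-5-methyl-5-(triethylsilyloxy)deca-1,8-dien-4-ol
Conditions: (−)-Ipc2BOMe, CH2=CHCH2MgBr, Et2O, 0 °C; then 11, −78 °C; NaOH, H2O2, 0 °C to rt
Reagents that add atoms: (−)-B-allyldiisopinocampheylborane (made in the flask), C=CCB([C@@H]1C[C@@H]2C[C@H]([C@H]1C)C2(C)C)[C@@H]1C[C@@H]2C[C@H]([C@H]1C)C2(C)C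
Why: Brown allylation through a closed six-membered chair transition state; the reagent derived from (+)-α-pinene should deliver allyl to the aldehyde face that gives (S)-C3, as it does with other α-branched aldehydes, and reagent control overrides the weak bias of the quaternary α-centre (methyl versus chain).

Step 9
Reactants: 12 (4S,5R,8Z)-9-iodo-5-methyl-5-(triethylsilyloxy)deca-1,8-dien-4-ol
Product: 13 (4S,5R,8Z)-4-(tert-butyldimethylsilyloxy)-9-iodo-5-methyl-5-(triethylsilyloxy)deca-1,8-diene
Conditions: tBuMe2SiOTf, 2,6-lutidine, CH2Cl2, −78 °C to 0 °C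
Reagents that add atoms: tert-butyldimethylsilyl trifluoromethanesulfonate, CC(C)(C)[Si](C)(C)OS(=O)(=O)C(F)(F)F
Why: Silyl triflate silylation of the hindered secondary alcohol; a robust silyl ether on C3 is wanted because a free C3 hydroxyl would later sit δ to the lactone carbonyl.

Step 10
Reactants: 13 (4S,5R,8Z)-4-(tert-butyldimethylsilyloxy)-9-iodo-5-methyl-5-(triethylsilyloxy)deca-1,8-diene
Product: 14 methyl (2E,5S,6R,9Z)-5-(tert-butyldimethylsilyloxy)-10-iodo-6-methyl-6-(triethylsilyloxy)undeca-2,9-dienoate
Conditions: methyl acrylate (5 equiv), RuCl2(=CHC6H5)(P(C6H11)3)(H2IMes) (second-generation Grubbs catalyst, 5 mol %), CH2Cl2, 40 °C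
Reagents that add atoms: methyl acrylate, C=CC(=O)OC
Why: Cross-metathesis of a terminal alkene with an acrylate favours the cross product and the E enoate; the hindered, electron-poor iodoalkene should not engage the catalyst.

Step 11
Reactants: 14 methyl (2E,5S,6R,9Z)-5-(tert-butyldimethylsilyloxy)-10-iodo-6-methyl-6-(triethylsilyloxy)undeca-2,9-dienoate
Product: 15 (2E,5S,6R,9Z)-5-(tert-butyldimethylsilyloxy)-10-iodo-6-methyl-6-(triethylsilyloxy)undeca-2,9-dien-1-ol
Conditions: iBu2AlH (2.2 equiv), CH2Cl2, −78 °C; Rochelle salt work-up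
Reagents that add atoms: none
Why: 1,2-Reduction of the enoate gives the E allylic alcohol with the alkene geometry intact; silyl ethers and the vinyl iodide are inert at −78 °C.

Step 12
Reactants: 15 (2E,5S,6R,9Z)-5-(tert-butyldimethylsilyloxy)-10-iodo-6-methyl-6-(triethylsilyloxy)undeca-2,9-dien-1-ol
Product: 16 methyl (2E,5S,6R,9Z)-5-(tert-butyldimethylsilyloxy)-10-iodo-6-methyl-6-(triethylsilyloxy)undeca-2,9-dien-1-yl carbonate
Conditions: ClCO2CH3, pyridine, CH2Cl2, 0 °C
Reagents that add atoms: methyl chloroformate, COC(=O)Cl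
Why: Acylation of the primary allylic alcohol gives the linear E carbonate, the standard electrophile for iridium-catalysed allylic substitution.

Step 13
Reactants: 16 methyl (2E,5S,6R,9Z)-5-(tert-butyldimethylsilyloxy)-10-iodo-6-methyl-6-(triethylsilyloxy)undeca-2,9-dien-1-yl carbonate; 17 dimethyl malonate
Product: 18 dimethyl 2-[(3R,5S,6R,9Z)-5-(tert-butyldimethylsilyloxy)-10-iodo-6-methyl-6-(triethylsilyloxy)undeca-1,9-dien-3-yl]propanedioate
Conditions: [Ir(cod)Cl]2 (2 mol %), (Sa,S,S)-O,O′-(1,1′-binaphthalene-2,2′-diyl)-N,N-bis(1-phenylethyl)phosphoramidite (4 mol %), 1,5,7-triazabicyclo[4.4.0]dec-5-ene (8 mol %), THF, 50 °C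
Reagents that add atoms: none
Why: Iridium-catalysed asymmetric allylic alkylation: ionisation of the carbonate gives a (π-allyl)iridium complex and methoxide, which deprotonates the malonate; the malonate should attack the substituted allyl terminus on the face opposite iridium, the ligand choosing the allyl face, which sets C1 and leaves the C14 vinyl group.

Step 14
Reactants: 18 dimethyl 2-[(3R,5S,6R,9Z)-5-(tert-butyldimethylsilyloxy)-10-iodo-6-methyl-6-(triethylsilyloxy)undeca-1,9-dien-3-yl]propanedioate
Product: 20 (3S,5S,6R,9Z)-5-(tert-butyldimethylsilyloxy)-3-ethenyl-10-iodo-6-methyl-6-(triethylsilyloxy)undec-9-enoic acid, via diacid 19 (not isolated)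
Conditions: LiOH, THF/CH3OH/H2O, 50 °C; 1 M HCl to pH 3, 0 °C; then pyridine, 110 °C
Reagents that add atoms: none
Why: Malonic ester saponification followed by thermal decarboxylation of the malonic acid through a six-membered transition state; C1 is not touched, and its descriptor changes from R to S only because the substituent priorities change.

Step 15
Reactants: 20 (3S,5S,6R,9Z)-5-(tert-butyldimethylsilyloxy)-3-ethenyl-10-iodo-6-methyl-6-(triethylsilyloxy)undec-9-enoic acid; 4 (2S)-2-[(4R)-2,2-dimethyl-1,3-dioxolan-4-yl]but-3-en-2-ol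
Product: 23 (2S)-2-[(4R)-2,2-dimethyl-1,3-dioxolan-4-yl]but-3-en-2-yl (3S,5S,6R,9Z)-5-(tert-butyldimethylsilyloxy)-3-ethenyl-10-iodo-6-methyl-6-(triethylsilyloxy)undec-9-enoate, via acid chloride 21 (not isolated), via lithium alkoxide 22 (not isolated)
Conditions: 20, 1-chloro-N,N,2-trimethylprop-1-en-1-amine, CH2Cl2, 0 °C to rt; 4, LiN(SiMe3)2, THF, −78 °C; combine, −78 °C to 0 °C
Reagents that add atoms: none
Why: Acylation of a preformed tertiary lithium alkoxide with an acid chloride made under neutral conditions is the forcing but standard way to esterify a hindered tertiary alcohol. The acid has no α-stereocentre, so passage through a ketene costs nothing, and the tied-back ketal keeps the alkoxide accessible and cannot migrate.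

Step 16
Reactants: 23 (2S)-2-[(4R)-2,2-dimethyl-1,3-dioxolan-4-yl]but-3-en-2-yl (3S,5S,6R,9Z)-5-(tert-butyldimethylsilyloxy)-3-ethenyl-10-iodo-6-methyl-6-(triethylsilyloxy)undec-9-enoate
Product: 24 (4S,7S)-4-[(2S,3R,6Z)-2-(tert-butyldimethylsilyloxy)-7-iodo-3-methyl-3-(triethylsilyloxy)oct-6-en-1-yl]-7-[(4R)-2,2-dimethyl-1,3-dioxolan-4-yl]-7-methyl-4,7-dihydrooxepin-2(3H)-one
Conditions: RuCl2(=CHC6H5)(P(C6H11)3)(H2IMes) (second-generation Grubbs catalyst, 10 mol %), toluene (1 mM), 80 °C, argon purge
Reagents that add atoms: none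
Why: Ring-closing olefin metathesis by the metallacyclobutane mechanism: the ruthenium benzylidene should exchange first with the unhindered vinyl group on C1 to give the C14 alkylidene, which adds across the vinyl group on the quaternary C12 to a ruthenacyclobutane; cycloreversion releases the lactone with the new C13=C14 bond and a ruthenium methylidene, and ethylene leaves the solution. The closest known reaction type is ring-closing metathesis of dienyl esters to seven-membered unsaturated lactones with ruthenium alkylidenes. The one ring formed, the seven-membered lactone O–C12–C13–C14–C1–C15–C16, is closed at carbon by intramolecular alkene–alkylidene metathesis, with the ester bond already in place. No stereocentre is formed; the only stereochemical element, the geometry of C13=C14, is forced cis by the ring size and is removed in step 17. The step needs site selectivity among three alkenes: the two vinyl groups react because they are monosubstituted, whereas the trisubstituted, iodine-bearing C7=C8 alkene is too hindered and electron-poor to enter the cycle. It also needs cyclisation to beat dimerisation at the C1 vinyl group; high dilution, the fully substituted C12 (which brings the two vinyl groups together) and the reversibility of dimer formation under ethylene loss should secure this.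

Step 17
Reactants: 24 (4S,7S)-4-[(2S,3R,6Z)-2-(tert-butyldimethylsilyloxy)-7-iodo-3-methyl-3-(triethylsilyloxy)oct-6-en-1-yl]-7-[(4R)-2,2-dimethyl-1,3-dioxolan-4-yl]-7-methyl-4,7-dihydrooxepin-2(3H)-one
Product: 25 (4S,7S)-4-[(2S,3R,6Z)-2-(tert-butyldimethylsilyloxy)-7-iodo-3-methyl-3-(triethylsilyloxy)oct-6-en-1-yl]-7-[(4R)-2,2-dimethyl-1,3-dioxolan-4-yl]-7-methyloxepan-2-one
Conditions: 2-nitrobenzenesulfonohydrazide (excess, in portions), Et3N, CH2Cl2, rt
Reagents that add atoms: none
Why: Diimide made in the flask transfers two hydrogens in a concerted syn fashion to the cis-disubstituted ring alkene; the trisubstituted iodoalkene reacts far more slowly, and the C–I bond is not at risk as it would be under catalytic hydrogenation.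

Step 18
Reactants: 25 (4S,7S)-4-[(2S,3R,6Z)-2-(tert-butyldimethylsilyloxy)-7-iodo-3-methyl-3-(triethylsilyloxy)oct-6-en-1-yl]-7-[(4R)-2,2-dimethyl-1,3-dioxolan-4-yl]-7-methyloxepan-2-one
Product: 26 (4S,7S)-4-[(2S,3R,6Z)-2-(tert-butyldimethylsilyloxy)-7-iodo-3-methyl-3-(triethylsilyloxy)oct-6-en-1-yl]-7-[(1R)-1,2-dihydroxyethyl]-7-methyloxepan-2-one
Conditions: AcOH/H2O/THF (3:1:1), 40 °C
Reagents that add atoms: none
Why: Acid-catalysed hydrolysis of the only ketal in the molecule; the secondary tert-butyldimethylsilyl ether and the hindered tertiary triethylsilyl ether hydrolyse much more slowly, and any silyl group lost from C4 is put back in step 19.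

Step 19
Reactants: 26 (4S,7S)-4-[(2S,3R,6Z)-2-(tert-butyldimethylsilyloxy)-7-iodo-3-methyl-3-(triethylsilyloxy)oct-6-en-1-yl]-7-[(1R)-1,2-dihydroxyethyl]-7-methyloxepan-2-one
Product: 27 (4S,7S)-7-[(1R)-1,2-bis(triethylsilyloxy)ethyl]-4-[(2S,3R,6Z)-2-(tert-butyldimethylsilyloxy)-7-iodo-3-methyl-3-(triethylsilyloxy)oct-6-en-1-yl]-7-methyloxepan-2-one
Conditions: Et3SiOTf (3 equiv), 2,6-lutidine, CH2Cl2, −78 °C to 0 °C
Reagents that add atoms: triethylsilyl trifluoromethanesulfonate, CC[Si](CC)(CC)OS(=O)(=O)C(F)(F)F
Why: Exhaustive silylation with the silyl triflate covers the primary C10 and the hindered secondary C11 hydroxyl, and sets up the selective unmasking of C10 in the next step.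

Step 20
Reactants: 27 (4S,7S)-7-[(1R)-1,2-bis(triethylsilyloxy)ethyl]-4-[(2S,3R,6Z)-2-(tert-butyldimethylsilyloxy)-7-iodo-3-methyl-3-(triethylsilyloxy)oct-6-en-1-yl]-7-methyloxepan-2-one
Product: 28 (2S)-2-{(2S,5S)-5-[(2S,3R,6Z)-2-(tert-butyldimethylsilyloxy)-7-iodo-3-methyl-3-(triethylsilyloxy)oct-6-en-1-yl]-2-methyl-7-oxooxepan-2-yl}-2-(triethylsilyloxy)acetaldehyde
Conditions: (COCl)2, DMSO, CH2Cl2, −78 °C to −30 °C; then Et3N, −78 °C to 0 °C
Reagents that add atoms: none
Why: Under Swern conditions a primary triethylsilyl ether is cleaved and oxidised in the same flask while secondary and tertiary silyl ethers stay on, so C10 becomes the aldehyde with C11 still protected; the low temperature guards the α-silyloxy centre C11, whose descriptor changes only through the priority rules.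

Step 21
Reactants: 28 (2S)-2-{(2S,5S)-5-[(2S,3R,6Z)-2-(tert-butyldimethylsilyloxy)-7-iodo-3-methyl-3-(triethylsilyloxy)oct-6-en-1-yl]-2-methyl-7-oxooxepan-2-yl}-2-(triethylsilyloxy)acetaldehyde
Product: 29 (4S,7S)-4-[(2S,3R,6Z)-2-(tert-butyldimethylsilyloxy)-7-iodo-3-methyl-3-(triethylsilyloxy)oct-6-en-1-yl]-7-methyl-7-[(1R)-1-(triethylsilyloxy)prop-2-en-1-yl]oxepan-2-one
Conditions: [Ph3PCH3]Br, KN(SiMe3)2, THF, 0 °C; then 28, −78 °C to 0 °C
Reagents that add atoms: methylidenetriphenylphosphorane (made in the flask), C=P(c1ccccc1)(c1ccccc1)c1ccccc1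
Why: Wittig methylenation adds C9; the aldehyde is far more electrophilic than the lactone of a tertiary alcohol, and addition at −78 °C to a ylide made with a slight deficit of base should avoid epimerisation at C11.

Step 22
Reactants: 29 (4S,7S)-4-[(2S,3R,6Z)-2-(tert-butyldimethylsilyloxy)-7-iodo-3-methyl-3-(triethylsilyloxy)oct-6-en-1-yl]-7-methyl-7-[(1R)-1-(triethylsilyloxy)prop-2-en-1-yl]oxepan-2-one
Product: 31 (1S,3S,4R,7Z,11R,12S)-3-(tert-butyldimethylsilyloxy)-4,8,12-trimethyl-4,11-bis(triethylsilyloxy)-13-oxabicyclo[10.3.2]heptadec-7-en-14-one, via alkylborane 30 (not isolated)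
Conditions: 9-BBN dimer, THF, 0 °C to rt; then slow addition to Pd(dppf)Cl2 (20 mol %), As(C6H5)3, Cs2CO3, DMF/THF/H2O, 50 °C (about 1 mM)
Reagents that add atoms: none
Why: Anti-Markovnikov hydroboration of the only terminal alkene, then intramolecular B-alkyl Suzuki–Miyaura coupling (oxidative addition of zerovalent palladium into the vinyl C–I bond, base-assisted transmetallation of the primary alkyl group, reductive elimination), forms C8–C9 with retention of the Z geometry and closes the 14-membered ring; no stereocentre is formed.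

Step 23
Reactants: 31 (1S,3S,4R,7Z,11R,12S)-3-(tert-butyldimethylsilyloxy)-4,8,12-trimethyl-4,11-bis(triethylsilyloxy)-13-oxabicyclo[10.3.2]heptadec-7-en-14-one
Product: 35 (1S,3S,4R,7Z,11R,12S)-3-(tert-butyldimethylsilyloxy)-4,8,12-trimethyl-15-methylidene-4,11-bis(triethylsilyloxy)-13-oxabicyclo[10.3.2]heptadec-7-en-14-one, via lithium enolate 32 (not isolated), via Mannich base 33 (not isolated), via ammonium iodide 34 (not isolated)
Conditions: LiN(iPr)2, THF, −78 °C; CH2=N(CH3)2 I (Eschenmoser's salt), −78 °C to rt; CH3I, CH3OH, rt; DBU, CH2Cl2, rt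
Reagents that add atoms: N,N-dimethylmethyleneiminium iodide (Eschenmoser's salt), C=[N+](C)C.[I-]
Why: α-Methylenation by enolate aminomethylation (Mannich reaction), quaternisation and base-induced elimination of trimethylamine; C15 is the only enolisable position, and the temporary centre at C15 disappears on elimination.

Step 24
Reactants: 35 (1S,3S,4R,7Z,11R,12S)-3-(tert-butyldimethylsilyloxy)-4,8,12-trimethyl-15-methylidene-4,11-bis(triethylsilyloxy)-13-oxabicyclo[10.3.2]heptadec-7-en-14-one
Product: 36 (1S,3S,4R,7Z,11R,12S)-3,4,11-trihydroxy-4,8,12-trimethyl-15-methylidene-13-oxabicyclo[10.3.2]heptadec-7-en-14-one (target)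
Conditions: HF·pyridine, pyridine, THF, 0 °C to rt
Reagents that add atoms: none
Why: Fluoride-driven cleavage of the three silyl ethers under buffered, weakly acidic conditions avoids the strong acid a ketal would need and the basic fluoride sources that could trigger conjugate addition or translactonisation of the C3 hydroxyl onto C16.

## Compound list

1 | (R)-glyceraldehyde acetonide, (4R)-2,2-dimethyl-1,3-dioxolane-4-carbaldehyde | O=C[C@H]1COC(C)(C)O1 | starting material
2 | 1-[(4R)-2,2-dimethyl-1,3-dioxolan-4-yl]prop-2-en-1-ol (carbinol epimers) | C=CC(O)[C@H]1COC(C)(C)O1 | intermediate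
3 | 1-[(4R)-2,2-dimethyl-1,3-dioxolan-4-yl]prop-2-en-1-one | C=CC(=O)[C@H]1COC(C)(C)O1 | intermediate
4 | (2S)-2-[(4R)-2,2-dimethyl-1,3-dioxolan-4-yl]but-3-en-2-ol | C=C[C@](C)(O)[C@H]1COC(C)(C)O1 | intermediate
5 | (R)-linalool, (3R)-3,7-dimethylocta-1,6-dien-3-ol | C=C[C@](C)(O)CCC=C(C)C | starting material
6 | (3R)-3,7-dimethyl-3-(triethylsilyloxy)octa-1,6-diene | C=C[C@](C)(O[Si](CC)(CC)CC)CCC=C(C)C | intermediate
7 | ozonide, 3,3-dimethyl-5-[(3R)-3-methyl-3-(triethylsilyloxy)pent-4-en-1-yl]-1,2,4-trioxolane | C=C[C@](C)(O[Si](CC)(CC)CC)CCC1OOC(C)(C)O1 | intermediate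
8 | (4R)-4-methyl-4-(triethylsilyloxy)hex-5-enal | C=C[C@](C)(O[Si](CC)(CC)CC)CCC=O | intermediate
9 | (3R,6Z)-7-iodo-3-methyl-3-(triethylsilyloxy)octa-1,6-diene | C=C[C@](C)(O[Si](CC)(CC)CC)CC/C=C(/C)I | intermediate
10 | (3R,6Z)-7-iodo-3-methyl-3-(triethylsilyloxy)oct-6-ene-1,2-diol (C2 epimers) | OCC(O)[C@](C)(O[Si](CC)(CC)CC)CC/C=C(/C)I | intermediate
11 | (2R,5Z)-6-iodo-2-methyl-2-(triethylsilyloxy)hept-5-enal | O=C[C@](C)(O[Si](CC)(CC)CC)CC/C=C(/C)I | intermediate
12 | (4S,5R,8Z)-9-iodo-5-methyl-5-(triethylsilyloxy)deca-1,8-dien-4-ol | C=CC[C@H](O)[C@](C)(O[Si](CC)(CC)CC)CC/C=C(/C)I | intermediate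
13 | (4S,5R,8Z)-4-(tert-butyldimethylsilyloxy)-9-iodo-5-methyl-5-(triethylsilyloxy)deca-1,8-diene | C=CC[C@H](O[Si](C)(C)C(C)(C)C)[C@](C)(O[Si](CC)(CC)CC)CC/C=C(/C)I | intermediate
14 | methyl (2E,5S,6R,9Z)-5-(tert-butyldimethylsilyloxy)-10-iodo-6-methyl-6-(triethylsilyloxy)undeca-2,9-dienoate | COC(=O)/C=C/C[C@H](O[Si](C)(C)C(C)(C)C)[C@](C)(O[Si](CC)(CC)CC)CC/C=C(/C)I | intermediate
15 | (2E,5S,6R,9Z)-5-(tert-butyldimethylsilyloxy)-10-iodo-6-methyl-6-(triethylsilyloxy)undeca-2,9-dien-1-ol | OC/C=C/C[C@H](O[Si](C)(C)C(C)(C)C)[C@](C)(O[Si](CC)(CC)CC)CC/C=C(/C)I | intermediate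
16 | methyl (2E,5S,6R,9Z)-5-(tert-butyldimethylsilyloxy)-10-iodo-6-methyl-6-(triethylsilyloxy)undeca-2,9-dien-1-yl carbonate | COC(=O)OC/C=C/C[C@H](O[Si](C)(C)C(C)(C)C)[C@](C)(O[Si](CC)(CC)CC)CC/C=C(/C)I | intermediate
17 | dimethyl malonate | COC(=O)CC(=O)OC | starting material
18 | dimethyl 2-[(3R,5S,6R,9Z)-5-(tert-butyldimethylsilyloxy)-10-iodo-6-methyl-6-(triethylsilyloxy)undeca-1,9-dien-3-yl]propanedioate | C=C[C@H](C(C(=O)OC)C(=O)OC)C[C@H](O[Si](C)(C)C(C)(C)C)[C@](C)(O[Si](CC)(CC)CC)CC/C=C(/C)I | intermediate
19 | 2-[(3R,5S,6R,9Z)-5-(tert-butyldimethylsilyloxy)-10-iodo-6-methyl-6-(triethylsilyloxy)undeca-1,9-dien-3-yl]propanedioic acid | C=C[C@H](C(C(=O)O)C(=O)O)C[C@H](O[Si](C)(C)C(C)(C)C)[C@](C)(O[Si](CC)(CC)CC)CC/C=C(/C)I | intermediate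
20 | (3S,5S,6R,9Z)-5-(tert-butyldimethylsilyloxy)-3-ethenyl-10-iodo-6-methyl-6-(triethylsilyloxy)undec-9-enoic acid | C=C[C@H](CC(=O)O)C[C@H](O[Si](C)(C)C(C)(C)C)[C@](C)(O[Si](CC)(CC)CC)CC/C=C(/C)I | intermediate
21 | (3S,5S,6R,9Z)-5-(tert-butyldimethylsilyloxy)-3-ethenyl-10-iodo-6-methyl-6-(triethylsilyloxy)undec-9-enoyl chloride | C=C[C@H](CC(=O)Cl)C[C@H](O[Si](C)(C)C(C)(C)C)[C@](C)(O[Si](CC)(CC)CC)CC/C=C(/C)I | intermediate
22 | lithium (2S)-2-[(4R)-2,2-dimethyl-1,3-dioxolan-4-yl]but-3-en-2-olate | C=C[C@](C)([O-])[C@H]1COC(C)(C)O1.[Li+] | intermediate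
23 | (2S)-2-[(4R)-2,2-dimethyl-1,3-dioxolan-4-yl]but-3-en-2-yl (3S,5S,6R,9Z)-5-(tert-butyldimethylsilyloxy)-3-ethenyl-10-iodo-6-methyl-6-(triethylsilyloxy)undec-9-enoate (metathesis precursor) | C=C[C@H](CC(=O)O[C@@](C)(C=C)[C@H]1COC(C)(C)O1)C[C@H](O[Si](C)(C)C(C)(C)C)[C@](C)(O[Si](CC)(CC)CC)CC/C=C(/C)I | intermediate
24 | (4S,7S)-4-[(2S,3R,6Z)-2-(tert-butyldimethylsilyloxy)-7-iodo-3-methyl-3-(triethylsilyloxy)oct-6-en-1-yl]-7-[(4R)-2,2-dimethyl-1,3-dioxolan-4-yl]-7-methyl-4,7-dihydrooxepin-2(3H)-one (metathesis product) | O=C1C[C@H](C[C@H](O[Si](C)(C)C(C)(C)C)[C@](C)(O[Si](CC)(CC)CC)CC/C=C(/C)I)C=C[C@@](C)([C@H]2COC(C)(C)O2)O1 | intermediate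
25 | (4S,7S)-4-[(2S,3R,6Z)-2-(tert-butyldimethylsilyloxy)-7-iodo-3-methyl-3-(triethylsilyloxy)oct-6-en-1-yl]-7-[(4R)-2,2-dimethyl-1,3-dioxolan-4-yl]-7-methyloxepan-2-one | O=C1C[C@H](C[C@H](O[Si](C)(C)C(C)(C)C)[C@](C)(O[Si](CC)(CC)CC)CC/C=C(/C)I)CC[C@@](C)([C@H]2COC(C)(C)O2)O1 | intermediate
26 | (4S,7S)-4-[(2S,3R,6Z)-2-(tert-butyldimethylsilyloxy)-7-iodo-3-methyl-3-(triethylsilyloxy)oct-6-en-1-yl]-7-[(1R)-1,2-dihydroxyethyl]-7-methyloxepan-2-one | O=C1C[C@H](C[C@H](O[Si](C)(C)C(C)(C)C)[C@](C)(O[Si](CC)(CC)CC)CC/C=C(/C)I)CC[C@@](C)([C@H](O)CO)O1 | intermediate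
27 | (4S,7S)-7-[(1R)-1,2-bis(triethylsilyloxy)ethyl]-4-[(2S,3R,6Z)-2-(tert-butyldimethylsilyloxy)-7-iodo-3-methyl-3-(triethylsilyloxy)oct-6-en-1-yl]-7-methyloxepan-2-one | O=C1C[C@H](C[C@H](O[Si](C)(C)C(C)(C)C)[C@](C)(O[Si](CC)(CC)CC)CC/C=C(/C)I)CC[C@@](C)([C@H](O[Si](CC)(CC)CC)CO[Si](CC)(CC)CC)O1 | intermediate
28 | (2S)-2-{(2S,5S)-5-[(2S,3R,6Z)-2-(tert-butyldimethylsilyloxy)-7-iodo-3-methyl-3-(triethylsilyloxy)oct-6-en-1-yl]-2-methyl-7-oxooxepan-2-yl}-2-(triethylsilyloxy)acetaldehyde (C10 aldehyde) | O=C1C[C@H](C[C@H](O[Si](C)(C)C(C)(C)C)[C@](C)(O[Si](CC)(CC)CC)CC/C=C(/C)I)CC[C@@](C)([C@H](O[Si](CC)(CC)CC)C=O)O1 | intermediate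
29 | (4S,7S)-4-[(2S,3R,6Z)-2-(tert-butyldimethylsilyloxy)-7-iodo-3-methyl-3-(triethylsilyloxy)oct-6-en-1-yl]-7-methyl-7-[(1R)-1-(triethylsilyloxy)prop-2-en-1-yl]oxepan-2-one | O=C1C[C@H](C[C@H](O[Si](C)(C)C(C)(C)C)[C@](C)(O[Si](CC)(CC)CC)CC/C=C(/C)I)CC[C@@](C)([C@H](O[Si](CC)(CC)CC)C=C)O1 | intermediate
30 | B-alkyl-9-borabicyclo[3.3.1]nonane from 29 (boron on C9) | O=C1C[C@H](C[C@H](O[Si](C)(C)C(C)(C)C)[C@](C)(O[Si](CC)(CC)CC)CC/C=C(/C)I)CC[C@@](C)([C@H](O[Si](CC)(CC)CC)CCB2C3CCCC2CCC3)O1 | intermediate
31 | (1S,3S,4R,7Z,11R,12S)-3-(tert-butyldimethylsilyloxy)-4,8,12-trimethyl-4,11-bis(triethylsilyloxy)-13-oxabicyclo[10.3.2]heptadec-7-en-14-one | C1C(=O)O[C@@]2(C)CC[C@H]1C[C@H](O[Si](C)(C)C(C)(C)C)[C@](C)(O[Si](CC)(CC)CC)CC/C=C(/C)CC[C@H]2O[Si](CC)(CC)CC | intermediate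
32 | lithium enolate of 31 (C15=C16–O–Li) | C1=C([O-])O[C@@]2(C)CC[C@H]1C[C@H](O[Si](C)(C)C(C)(C)C)[C@](C)(O[Si](CC)(CC)CC)CC/C=C(/C)CC[C@H]2O[Si](CC)(CC)CC.[Li+] | intermediate
33 | 15-[(dimethylamino)methyl] derivative of 31 (C15 epimers) | CN(C)CC1C(=O)O[C@@]2(C)CC[C@H]1C[C@H](O[Si](C)(C)C(C)(C)C)[C@](C)(O[Si](CC)(CC)CC)CC/C=C(/C)CC[C@H]2O[Si](CC)(CC)CC | intermediate
34 | 15-[(trimethylammonio)methyl] derivative of 31, iodide (C15 epimers) | C[N+](C)(C)CC1C(=O)O[C@@]2(C)CC[C@H]1C[C@H](O[Si](C)(C)C(C)(C)C)[C@](C)(O[Si](CC)(CC)CC)CC/C=C(/C)CC[C@H]2O[Si](CC)(CC)CC.[I-] | intermediate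
35 | (1S,3S,4R,7Z,11R,12S)-3-(tert-butyldimethylsilyloxy)-4,8,12-trimethyl-15-methylidene-4,11-bis(triethylsilyloxy)-13-oxabicyclo[10.3.2]heptadec-7-en-14-one | C=C1C(=O)O[C@@]2(C)CC[C@H]1C[C@H](O[Si](C)(C)C(C)(C)C)[C@](C)(O[Si](CC)(CC)CC)CC/C=C(/C)CC[C@H]2O[Si](CC)(CC)CC | intermediate
36 | (1S,3S,4R,7Z,11R,12S)-3,4,11-trihydroxy-4,8,12-trimethyl-15-methylidene-13-oxabicyclo[10.3.2]heptadec-7-en-14-one | C=C1C(=O)O[C@@]2(C)CC[C@H]1C[C@H](O)[C@](C)(O)CC/C=C(/C)CC[C@H]2O | target

## Step count and least certain steps

Total: 24 steps. The longest linear sequence is 21 steps (steps 4 to 24, from 5); the three-step branch from 1 (steps 1 to 3) joins at step 15.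

Step 16 (key step). The most likely failure is unproductive loading followed by oligomerisation. The alkylidene formed at C14 may find the vinyl group on the quaternary C12 too shielded, and the ester prefers its extended conformer, so intermolecular metathesis or alkene migration by ruthenium hydrides can outrun ring closure. The fallback sets out from 20 and 4 and returns at 25. The same C13=C14 bond is made between the two free fragments by cross-metathesis of 20 with the tertiary allylic alcohol 4 (same catalyst), giving the E hydroxy acid F1. Diimide reduction gives the saturated hydroxy acid F2. The ring is then closed at oxygen by lactonisation through the 2,4,6-trichlorobenzoyl mixed anhydride with DMAP at high dilution, which gives 25. This is the lactonisation of a tertiary alcohol that the main plan avoids, so it is a second choice.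

Step 15. The acylation may stall. The acid chloride can lose HCl to a ketene that dimerises, or the hindered alkoxide may attack too slowly and instead deprotonate. The fallback sets out from 4 and 16 and returns at 23. Alcohol 4 is acylated with the small, reactive methyl malonyl chloride (pyridine, CH2Cl2; the acyl ketene pathway copes with hindered alcohols) to the mixed malonate F3. F3 then replaces 17 as the nucleophile in the iridium-catalysed allylation of 16, giving the allylated mixed malonate F4 (epimers at the malonate carbon, of no consequence). Krapcho demethoxycarbonylation (LiCl, wet DMSO, 130 °C) removes only the methyl ester carboxyl and gives 23.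

Step 22. The alkylborane may be consumed by intermolecular coupling, protodeboronation or β-hydride elimination before the 14-membered ring closes, because the chain must fold a Z-trisubstituted alkene and a lactone into one ring. The fallback sets out from 29 and returns at 31. Stille coupling of the vinyl iodide with tributyl(vinyl)stannane (retention) gives the triene F5. Ring-closing metathesis between the new diene terminus and the C11 vinyl group gives the macrocyclic diene F6, with C9=C10 in the ring. Diimide then reduces the disubstituted C9=C10 alkene in preference to the trisubstituted C7=C8 alkene, giving 31.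

Step 3. Facial selectivity may be poor if chelation is incomplete, since the ketal oxygen is a weak donor, and conjugate addition or enolisation at C11 can compete. The fallback sets out from 1 and returns at 4, and inverts both the order of the additions and the control element. CH3MgBr addition to 1 gives the secondary alcohol F7, and Dess–Martin oxidation gives the methyl ketone F8. Vinyl addition with the non-chelating titanium reagent CH2=CHTi(OiPr)3 (Felkin–Anh control, nucleophile anti to the C11–O bond) should then give the same (S)-configured 4, because exchanging both the entering group and the face leaves the configuration unchanged.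

Step 18. A protecting group may be lost: the ketal is deactivated by the neighbouring acyloxy-bearing carbon, so the C3 or C4 silyl ether could be cleaved before hydrolysis is complete, and a free C3 hydroxyl could then translactonise. The fallback sets out from 4 and 20 and returns at 27; it avoids any ketal cleavage after ring closure. Alcohol 4 is hydrolysed (aqueous AcOH) to the triol F9, and the primary and secondary hydroxyls are silylated (Et3SiCl, imidazole) to the bis-silyl ether F10. F10 is esterified with 21 under non-basic conditions (DMAP, pyridine, CH2Cl2, 40 °C, so that no alkoxide can trigger silyl migration) to the ester F11. The same metathesis closes the ring to the unsaturated lactone F12, and diimide reduction gives 27.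

## Further compounds

F1 | step 16 | (3S,4E,6S)-3-[(2S,3R,6Z)-2-(tert-butyldimethylsilyloxy)-7-iodo-3-methyl-3-(triethylsilyloxy)oct-6-en-1-yl]-6-[(4R)-2,2-dimethyl-1,3-dioxolan-4-yl]-6-hydroxyhept-4-enoic acid | O[C@@](C)(/C=C/[C@H](CC(=O)O)C[C@H](O[Si](C)(C)C(C)(C)C)[C@](C)(O[Si](CC)(CC)CC)CC/C=C(/C)I)[C@H]1COC(C)(C)O1
F2 | step 16 | (3S,6S)-3-[(2S,3R,6Z)-2-(tert-butyldimethylsilyloxy)-7-iodo-3-methyl-3-(triethylsilyloxy)oct-6-en-1-yl]-6-[(4R)-2,2-dimethyl-1,3-dioxolan-4-yl]-6-hydroxyheptanoic acid | O[C@@](C)(CC[C@H](CC(=O)O)C[C@H](O[Si](C)(C)C(C)(C)C)[C@](C)(O[Si](CC)(CC)CC)CC/C=C(/C)I)[C@H]1COC(C)(C)O1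
F3 | step 15 | methyl (2S)-2-[(4R)-2,2-dimethyl-1,3-dioxolan-4-yl]but-3-en-2-yl propanedioate | COC(=O)CC(=O)O[C@@](C)(C=C)[C@H]1COC(C)(C)O1
F4 | step 15 | methyl (2S)-2-[(4R)-2,2-dimethyl-1,3-dioxolan-4-yl]but-3-en-2-yl 2-[(3R,5S,6R,9Z)-5-(tert-butyldimethylsilyloxy)-10-iodo-6-methyl-6-(triethylsilyloxy)undeca-1,9-dien-3-yl]propanedioate (malonate-carbon epimers) | C=C[C@H](C(C(=O)OC)C(=O)O[C@@](C)(C=C)[C@H]1COC(C)(C)O1)C[C@H](O[Si](C)(C)C(C)(C)C)[C@](C)(O[Si](CC)(CC)CC)CC/C=C(/C)I
F5 | step 22 | (4S,7S)-4-[(2S,3R,6Z)-2-(tert-butyldimethylsilyloxy)-3,7-dimethyl-3-(triethylsilyloxy)nona-6,8-dien-1-yl]-7-methyl-7-[(1R)-1-(triethylsilyloxy)prop-2-en-1-yl]oxepan-2-one | O=C1C[C@H](C[C@H](O[Si](C)(C)C(C)(C)C)[C@](C)(O[Si](CC)(CC)CC)CC/C=C(/C)C=C)CC[C@@](C)([C@H](O[Si](CC)(CC)CC)C=C)O1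
F6 | step 22 | (1S,3S,4R,7Z,11R,12S)-3-(tert-butyldimethylsilyloxy)-4,8,12-trimethyl-4,11-bis(triethylsilyloxy)-13-oxabicyclo[10.3.2]heptadeca-7,9-dien-14-one (C9=C10 of either geometry) | C1C(=O)O[C@@]2(C)CC[C@H]1C[C@H](O[Si](C)(C)C(C)(C)C)[C@](C)(O[Si](CC)(CC)CC)CC/C=C(/C)C=C[C@H]2O[Si](CC)(CC)CC
F7 | step 3 | 1-[(4R)-2,2-dimethyl-1,3-dioxolan-4-yl]ethan-1-ol (carbinol epimers) | CC(O)[C@H]1COC(C)(C)O1
F8 | step 3 | 1-[(4R)-2,2-dimethyl-1,3-dioxolan-4-yl]ethan-1-one | CC(=O)[C@H]1COC(C)(C)O1
F9 | step 18 | (2R,3S)-3-methylpent-4-ene-1,2,3-triol | C=C[C@](C)(O)[C@H](O)CO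
F10 | step 18 | (3S,4R)-3-methyl-4,5-bis(triethylsilyloxy)pent-1-en-3-ol | C=C[C@](C)(O)[C@H](O[Si](CC)(CC)CC)CO[Si](CC)(CC)CC
F11 | step 18 | (3S,4R)-3-methyl-4,5-bis(triethylsilyloxy)pent-1-en-3-yl (3S,5S,6R,9Z)-5-(tert-butyldimethylsilyloxy)-3-ethenyl-10-iodo-6-methyl-6-(triethylsilyloxy)undec-9-enoate | C=C[C@H](CC(=O)O[C@@](C)(C=C)[C@H](O[Si](CC)(CC)CC)CO[Si](CC)(CC)CC)C[C@H](O[Si](C)(C)C(C)(C)C)[C@](C)(O[Si](CC)(CC)CC)CC/C=C(/C)I
F12 | step 18 | (4S,7S)-7-[(1R)-1,2-bis(triethylsilyloxy)ethyl]-4-[(2S,3R,6Z)-2-(tert-butyldimethylsilyloxy)-7-iodo-3-methyl-3-(triethylsilyloxy)oct-6-en-1-yl]-7-methyl-4,7-dihydrooxepin-2(3H)-one | O=C1C[C@H](C[C@H](O[Si](C)(C)C(C)(C)C)[C@](C)(O[Si](CC)(CC)CC)CC/C=C(/C)I)C=C[C@@](C)([C@H](O[Si](CC)(CC)CC)CO[Si](CC)(CC)CC)O1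
A1 | alternative 1 | seco diyne lactone: oxepan-2-one with C12 methyl, a C11 tert-butyldimethylsilyloxy chain ending in a methyl-capped C5 alkyne, and a C3 triethylsilyloxy side chain ending in a methyl-capped C4 alkyne | CC#CC/C=C(/C)CC[C@@H](O[Si](C)(C)C(C)(C)C)[C@]1(C)CC[C@@H](C[C@H](O[Si](CC)(CC)CC)C#CC)CC(=O)O1
A2 | alternative 1 | bicyclic lactone cycloalkyne (C4≡C5; C3 triethylsilyl ether, C11 tert-butyldimethylsilyl ether) | C1C(=O)O[C@@]2(C)CC[C@H]1C[C@H](O[Si](CC)(CC)CC)C#CC/C=C(/C)CC[C@H]2O[Si](C)(C)C(C)(C)C
A3 | alternative 2 | macrocyclic enol triflate: 14-membered carbocycle with 1-(trifluoromethylsulfonyloxy)ethenyl on C1, free C12 hydroxyl, C11 tert-butyldimethylsilyl ether, C3/C4 acetonide | C=C(OS(=O)(=O)C(F)(F)F)[C@H]1CC[C@](C)(O)[C@H](O[Si](C)(C)C(C)(C)C)CC/C(C)=C\CC[C@@]2(C)OC(C)(C)O[C@H]2C1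
A4 | alternative 2 | protected target (C11 tert-butyldimethylsilyl ether, C3/C4 acetonide) | C=C1C(=O)O[C@@]2(C)CC[C@H]1C[C@@H]3OC(C)(C)O[C@]3(C)CC/C=C(/C)CC[C@H]2O[Si](C)(C)C(C)(C)C
A5 | alternative 3 | seco lactone: oxepan-2-one with C11 vinyl carbinol tert-butyldimethylsilyl ether, C3/C4 acetonide and Z-iodoalkene | O=C1C[C@H](C[C@@H]2OC(C)(C)O[C@]2(C)CC/C=C(/C)I)CC[C@@](C)([C@H](O[Si](C)(C)C(C)(C)C)C=C)O1
A6 | alternative 3 | protected bicyclic lactone lacking only the exocyclic methylene | C1C(=O)O[C@@]2(C)CC[C@H]1C[C@@H]3OC(C)(C)O[C@]3(C)CC/C=C(/C)CC[C@H]2O[Si](C)(C)C(C)(C)C
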